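**Retrosynthetic overview**
1. The cis-4,5-epoxide comes from an invertive cyclodehydration of a (4R,5R)-diol, which comes from syn-dihydroxylation of an (E)-cyclodecenone.
2. The ten-membered carbocycle comes from a CO2-extruding ring contraction (12 to 10, forming C2–C3) of an allyl β-keto macrolactone. This is the key step.
3. The macrolactone comes from acylketene trapping by the C3–OH. The β-keto ester comes from the C1 acid plus a malonate unit, and the C3–OH from allylic oxidation of an isobutenyl group.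
4. C8 comes from a 1,3-syn reduction and C10 from a copper–bis(oxazoline) pyruvate aldol. C7 and C11 come from a three-component coupling on a butenolide, and C6 from an asymmetric alkynylation of prenal.
5. Order of ring formation: γ-lactone, twelve-membered lactone, ten-membered carbocycle, oxirane.

Assumption: germacrane numbering is used (C1 = ring ketone, C12 = lactone carbonyl); the SMILES is read as 4R,5S,6S,7R,8S,10R,11R, that is a cis-4,5-epoxide on a trans-fused 12,6-olide; each chiral ligand is named in the enantiomeric form expected from its usual model to give the drawn centre.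

**Step 1**
Reactants: 1 3-methylbut-2-enal; 2 methyl propiolate
Product: 3 methyl (4R)-4-hydroxy-6-methylhept-5-en-2-ynoate
Conditions: Me2Zn (3 equiv), (S,S)-ProPhenol (10 mol%), toluene, 0 °C; aq NH4Cl
Reagents that add atoms: none
Why: Catalytic asymmetric alkynylation of an enal (dinuclear zinc ProPhenol type), in which the chiral zinc pocket delivers the zinc propiolate to one aldehyde face and sets C6.

**Step 2**
Reactants: 3 methyl (4R)-4-hydroxy-6-methylhept-5-en-2-ynoate
Product: 5 (5S)-5-(2-methylprop-1-enyl)furan-2(5H)-one, via methyl (2Z,4S)-4-hydroxy-6-methylhepta-2,5-dienoate 4 (not isolated)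
Conditions: H2 (1 atm), Pd/CaCO3 poisoned with Pb(OAc)2, quinoline, EtOAc, rt; then SiO2
Reagents that add atoms: none
Why: Lindlar-type cis semihydrogenation stops at the Z-enoate, whose hydroxyl lactonises onto the ester to give the butenolide without touching C6 or the trisubstituted alkene.

**Step 3**
Reactants: 5 (5S)-5-(2-methylprop-1-enyl)furan-2(5H)-one; 6 ethyl vinyl ether; 7 formaldehyde
Product: 11 [(3R,4S,5R)-4-(1-ethoxyvinyl)-5-(2-methylprop-1-enyl)-2-oxooxolan-3-yl]methyl acetate, via (1-ethoxyvinyl)lithium 8 (not isolated), via lithium bis(1-ethoxyvinyl)cuprate 9 (not isolated), via hydroxymethyl lactone lithium alkoxide 10 (not isolated)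
Conditions: 6, t-BuLi, THF, −78 to 0 °C; CuI (0.5 equiv), −40 °C; 5, −78 °C; CH2O (gas), −78 °C; Ac2O, −78 to 0 °C; NH4Cl/NH3 buffer
Reagents that add atoms: acetic anhydride CC(=O)OC(C)=O
Why: Tandem cuprate conjugate addition and enolate aldol (three-component coupling) with O-acetylation, in which the acyl-anion equivalent adds to C7 anti to the C6 side chain and formaldehyde attacks the enolate anti to the new C7 group, giving the all-trans lactone (C7, C11).

**Step 4**
Reactants: 12 pyruvic acid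
Product: 13 tert-butyl pyruvate
Conditions: isobutene, H2SO4 (cat.), CH2Cl2, rt, sealed flask
Reagents that add atoms: isobutene CC(C)=C
Why: Acid-catalysed addition of the acid to isobutene (tert-butyl ester protection) gives a bulky ester that later resists lactonisation by the C8 hydroxyl.

**Step 5**
Reactants: 11 [(3R,4S,5R)-4-(1-ethoxyvinyl)-5-(2-methylprop-1-enyl)-2-oxooxolan-3-yl]methyl acetate; 13 tert-butyl pyruvate
Product: 14 tert-butyl (2R)-4-[(2R,3S,4R)-4-(acetoxymethyl)-2-(2-methylprop-1-enyl)-5-oxooxolan-3-yl]-2-hydroxy-2-methyl-4-oxobutanoate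
Conditions: Cu(OTf)2 (10 mol%), (R,R)-t-Bu-box (11 mol%), CH2Cl2, −78 to −40 °C; then 1 M HCl, THF, 0 °C
Reagents that add atoms: water O
Why: Evans-type Mukaiyama aldol addition of the enol ether to pyruvate chelated on divalent copper, where the bis(oxazoline) blocks one ketone face and sets C10 as R; the acid work-up unmasks the C8 ketone with C7 held in its favoured trans arrangement.

**Step 6**
Reactants: 14 tert-butyl (2R)-4-[(2R,3S,4R)-4-(acetoxymethyl)-2-(2-methylprop-1-enyl)-5-oxooxolan-3-yl]-2-hydroxy-2-methyl-4-oxobutanoate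
Product: 15 tert-butyl (2R,4S)-4-[(2R,3R,4R)-4-(acetoxymethyl)-2-(2-methylprop-1-enyl)-5-oxooxolan-3-yl]-2,4-dihydroxy-2-methylbutanoate
Conditions: Et2BOMe, THF/MeOH 4:1, −78 °C; NaBH4; MeOH co-evaporation
Reagents that add atoms: none
Why: Narasaka–Prasad reduction, in which external hydride attacks the six-membered boron chelate of the β-hydroxy ketone to give the 1,3-syn diol (C8 S) while esters and lactone survive at −78 °C.

**Step 7**
Reactants: 15 tert-butyl (2R,4S)-4-[(2R,3R,4R)-4-(acetoxymethyl)-2-(2-methylprop-1-enyl)-5-oxooxolan-3-yl]-2,4-dihydroxy-2-methylbutanoate; 16 tigloyl chloride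
Product: 18 tert-butyl (2R,4S)-2-acetoxy-4-[(2R,3R,4R)-4-(acetoxymethyl)-2-(2-methylprop-1-enyl)-5-oxooxolan-3-yl]-2-methyl-4-[(E)-2-methylbut-2-enoyloxy]butanoate, via C8 mono-tiglate 17 (not isolated)
Conditions: 16, pyridine, DMAP (cat.), CH2Cl2, 0 °C; then Ac2O, DMAP, 35 °C
Reagents that add atoms: acetic anhydride CC(=O)OC(C)=O
Why: Sequential DMAP-catalysed acylation in one pot, in which the secondary C8 hydroxyl takes the acid chloride first and the tertiary C10 hydroxyl is then acetylated under forcing conditions, with no stereocentre touched.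

**Step 8**
Reactants: 18 tert-butyl (2R,4S)-2-acetoxy-4-[(2R,3R,4R)-4-(acetoxymethyl)-2-(2-methylprop-1-enyl)-5-oxooxolan-3-yl]-2-methyl-4-[(E)-2-methylbut-2-enoyloxy]butanoate
Product: 20 (2R,4S)-2-acetoxy-4-[(2R,3R,4R)-4-(acetoxymethyl)-2-(2-methylprop-1-enyl)-5-oxooxolan-3-yl]-2-methyl-4-[(E)-2-methylbut-2-enoyloxy]butanoic acid, via trimethylsilyl ester 19 (not isolated)
Conditions: TMSOTf, 2,6-lutidine, CH2Cl2, 0 °C; pH 4 buffer
Reagents that add atoms: none
Why: Silyl triflate mediated cleavage of the tert-butyl ester (loss of isobutene, then hydrolysis of the silyl ester) is selective over the acetates, the tiglate and the allylic lactone.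

**Step 9**
Reactants: 20 (2R,4S)-2-acetoxy-4-[(2R,3R,4R)-4-(acetoxymethyl)-2-(2-methylprop-1-enyl)-5-oxooxolan-3-yl]-2-methyl-4-[(E)-2-methylbut-2-enoyloxy]butanoic acid
Product: 21 (2R,4S)-2-acetoxy-4-[(2R,3R,4R)-4-(acetoxymethyl)-2-[(1E)-3-hydroxy-2-methylprop-1-enyl]-5-oxooxolan-3-yl]-2-methyl-4-[(E)-2-methylbut-2-enoyloxy]butanoic acid
Conditions: SeO2 (0.3 equiv), t-BuOOH, CH2Cl2, 0 °C to rt
Reagents that add atoms: tert-butyl hydroperoxide (terminal oxygen source, relayed by SeO2) CC(C)(C)OO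
Why: Catalytic SeO2 allylic oxidation (ene reaction then 2,3-shift) picks the E-methyl of the gem-dimethyl alkene and gives the E-allylic alcohol, while the electron-poor tiglate alkene is inert.

**Step 10**
Reactants: 21 (2R,4S)-2-acetoxy-4-[(2R,3R,4R)-4-(acetoxymethyl)-2-[(1E)-3-hydroxy-2-methylprop-1-enyl]-5-oxooxolan-3-yl]-2-methyl-4-[(E)-2-methylbut-2-enoyloxy]butanoic acid; 22 methyl hydrogen malonate
Product: 25 methyl (4R,6S)-4-acetoxy-6-[(2R,3R,4R)-4-(acetoxymethyl)-2-[(1E)-3-hydroxy-2-methylprop-1-enyl]-5-oxooxolan-3-yl]-4-methyl-3-oxo-6-[(E)-2-methylbut-2-enoyloxy]hexanoate, via magnesium bis(methyl malonate) 23 (not isolated), via acyl imidazolide 24 (not isolated)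
Conditions: 21, CDI (1.0 equiv), THF, 0 °C; Mg(O2CCH2CO2Me)2 (from 22 and Mg(OEt)2), THF, rt; 0.5 M HCl
Reagents that add atoms: none
Why: Masamune–Brooks decarboxylative Claisen homologation, in which the acid consumes CDI much faster than the alcohol and the near-neutral magnesium enolate installs C2 and the ester carbon without harming the base-sensitive β-acetoxy lactone.

**Step 11**
Reactants: 25 methyl (4R,6S)-4-acetoxy-6-[(2R,3R,4R)-4-(acetoxymethyl)-2-[(1E)-3-hydroxy-2-methylprop-1-enyl]-5-oxooxolan-3-yl]-4-methyl-3-oxo-6-[(E)-2-methylbut-2-enoyloxy]hexanoate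
Product: 27 twelve-membered (E)-allyl β-keto lactone (ring C1–C2–C(=O)–O–C3 to C10; 6R,7R,8S,10R,11R), via acylketene 26 (not isolated)
Conditions: xylene (0.5 mM), 140 °C, slow addition
Reagents that add atoms: none
Why: Thermal loss of methanol gives acylketene 26, which the remote primary allylic alcohol traps under high dilution (Boeckman-type acylketene macrolactonisation) under neutral conditions.

**Step 12**
Reactants: 27 twelve-membered (E)-allyl β-keto lactone
Product: 29 (4E,6R,7R,8S,10R,11R)-10,13-diacetoxy-1-oxo-8-tigloyloxygermacr-4-en-12,6-olide, via ring β-keto acid 28 (not isolated)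
Conditions: Pd(PPh3)4 (10 mol%), THF (1 mM), 50 °C
Reagents that add atoms: none
Why: Proposed new method: zerovalent palladium ionises the primary allylic C3–O bond of the macrolactone, the freed β-keto carboxylate stays tethered to the syn-η3-allyl cation, passes its C2 proton to the carboxylate and attacks the unhindered C3 terminus as a soft enolate, so that C2–C3 closes the ten-membered ring with the E geometry kept and loss of CO2 from 28 makes the 12 to 10 contraction irreversible; the closest known reactions are the Tsuji–Saegusa decarboxylative allylation of acyclic allyl β-keto esters and Trost-type macrocyclic allylic alkylation, neither of which has been shown on a macrolactone that contracts to a medium carbocycle.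

**Step 13**
Reactants: 29 (4E,6R,7R,8S,10R,11R)-10,13-diacetoxy-1-oxo-8-tigloyloxygermacr-4-en-12,6-olide
Product: 30 (4R,5R,6S,7R,8S,10R,11R)-10,13-diacetoxy-4,5-dihydroxy-1-oxo-8-tigloyloxygermacran-12,6-olide
Conditions: OsO4 (5 mol%), NMO, acetone/H2O, 0 °C
Reagents that add atoms: N-methylmorpholine N-oxide C[N+]1([O-])CCOCC1; water O
Why: Upjohn dihydroxylation, in which the strained E-alkene reacts ahead of the tiglate and OsO4 adds syn to the open peripheral face (the face used in epoxidations of costunolide-type germacranolides), setting C4 as R and giving C5 as R.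

**Step 14**
Reactants: 30 (4R,5R,6S,7R,8S,10R,11R)-10,13-diacetoxy-4,5-dihydroxy-1-oxo-8-tigloyloxygermacran-12,6-olide
Product: 31 (4R,5S,6S,7R,8S,10R,11R)-10,13-diacetoxy-4,5-epoxy-1-oxo-8-tigloyloxygermacran-12,6-olide (target)
Conditions: PPh3, DIAD, toluene, 0 to 50 °C
Reagents that add atoms: none
Why: Mitsunobu-type cyclodehydration, in which the secondary C5 hydroxyl becomes the oxyphosphonium leaving group and is displaced by the tertiary C4 oxygen with inversion at C5 and retention at C4, turning the threo diol into the cis-epoxide under neutral conditions.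

**Compound list**
1 | 3-methylbut-2-enal | CC(C)=CC=O | starting material
2 | methyl propiolate | C#CC(=O)OC | starting material
3 | methyl (4R)-4-hydroxy-6-methylhept-5-en-2-ynoate | CC(C)=C[C@@H](O)C#CC(=O)OC | intermediate
4 | methyl (2Z,4S)-4-hydroxy-6-methylhepta-2,5-dienoate | CC(C)=C[C@@H](O)/C=C\C(=O)OC | intermediate
5 | (5S)-5-(2-methylprop-1-enyl)furan-2(5H)-one | CC(C)=C[C@H]1OC(=O)C=C1 | intermediate
6 | ethyl vinyl ether | C=COCC | starting material
7 | formaldehyde | C=O | starting material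
8 | (1-ethoxyvinyl)lithium | [Li]C(=C)OCC | intermediate
9 | lithium bis(1-ethoxyvinyl)cuprate | [Li+].C=C(OCC)[Cu-]C(=C)OCC | intermediate
10 | lithium alkoxide of (3R,4S,5R)-4-(1-ethoxyvinyl)-3-(hydroxymethyl)-5-(2-methylprop-1-enyl)oxolan-2-one | [Li+].CC(C)=C[C@H]1OC(=O)[C@@H](C[O-])[C@@H]1C(=C)OCC | intermediate
11 | [(3R,4S,5R)-4-(1-ethoxyvinyl)-5-(2-methylprop-1-enyl)-2-oxooxolan-3-yl]methyl acetate | CC(C)=C[C@H]1OC(=O)[C@@H](COC(C)=O)[C@@H]1C(=C)OCC | intermediate
12 | pyruvic acid | CC(=O)C(=O)O | starting material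
13 | tert-butyl pyruvate | CC(=O)C(=O)OC(C)(C)C | intermediate
14 | tert-butyl (2R)-4-[(2R,3S,4R)-4-(acetoxymethyl)-2-(2-methylprop-1-enyl)-5-oxooxolan-3-yl]-2-hydroxy-2-methyl-4-oxobutanoate | CC(C)=C[C@H]1OC(=O)[C@@H](COC(C)=O)[C@@H]1C(=O)C[C@@](C)(O)C(=O)OC(C)(C)C | intermediate
15 | tert-butyl (2R,4S)-4-[(2R,3R,4R)-4-(acetoxymethyl)-2-(2-methylprop-1-enyl)-5-oxooxolan-3-yl]-2,4-dihydroxy-2-methylbutanoate | CC(C)=C[C@H]1OC(=O)[C@@H](COC(C)=O)[C@@H]1[C@@H](O)C[C@@](C)(O)C(=O)OC(C)(C)C | intermediate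
16 | tigloyl chloride ((E)-2-methylbut-2-enoyl chloride) | C/C=C(\C)C(=O)Cl | starting material
17 | C8 mono-tiglate of 15 (C10 hydroxyl free) | CC(C)=C[C@H]1OC(=O)[C@@H](COC(C)=O)[C@@H]1[C@@H](OC(=O)/C(C)=C/C)C[C@@](C)(O)C(=O)OC(C)(C)C | intermediate
18 | tert-butyl (2R,4S)-2-acetoxy-4-[(2R,3R,4R)-4-(acetoxymethyl)-2-(2-methylprop-1-enyl)-5-oxooxolan-3-yl]-2-methyl-4-[(E)-2-methylbut-2-enoyloxy]butanoate | CC(C)=C[C@H]1OC(=O)[C@@H](COC(C)=O)[C@@H]1[C@@H](OC(=O)/C(C)=C/C)C[C@@](C)(OC(C)=O)C(=O)OC(C)(C)C | intermediate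
19 | trimethylsilyl ester corresponding to 18 | CC(C)=C[C@H]1OC(=O)[C@@H](COC(C)=O)[C@@H]1[C@@H](OC(=O)/C(C)=C/C)C[C@@](C)(OC(C)=O)C(=O)O[Si](C)(C)C | intermediate
20 | (2R,4S)-2-acetoxy-4-[(2R,3R,4R)-4-(acetoxymethyl)-2-(2-methylprop-1-enyl)-5-oxooxolan-3-yl]-2-methyl-4-[(E)-2-methylbut-2-enoyloxy]butanoic acid | CC(C)=C[C@H]1OC(=O)[C@@H](COC(C)=O)[C@@H]1[C@@H](OC(=O)/C(C)=C/C)C[C@@](C)(OC(C)=O)C(=O)O | intermediate
21 | (2R,4S)-2-acetoxy-4-[(2R,3R,4R)-4-(acetoxymethyl)-2-[(1E)-3-hydroxy-2-methylprop-1-enyl]-5-oxooxolan-3-yl]-2-methyl-4-[(E)-2-methylbut-2-enoyloxy]butanoic acid | OC/C(C)=C/[C@H]1OC(=O)[C@@H](COC(C)=O)[C@@H]1[C@@H](OC(=O)/C(C)=C/C)C[C@@](C)(OC(C)=O)C(=O)O | intermediate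
22 | methyl hydrogen malonate | COC(=O)CC(=O)O | starting material
23 | magnesium bis(methyl malonate) | [Mg+2].COC(=O)CC(=O)[O-].COC(=O)CC(=O)[O-] | intermediate
24 | acyl imidazolide of 21 | OC/C(C)=C/[C@H]1OC(=O)[C@@H](COC(C)=O)[C@@H]1[C@@H](OC(=O)/C(C)=C/C)C[C@@](C)(OC(C)=O)C(=O)n1ccnc1 | intermediate
25 | methyl (4R,6S)-4-acetoxy-6-[(2R,3R,4R)-4-(acetoxymethyl)-2-[(1E)-3-hydroxy-2-methylprop-1-enyl]-5-oxooxolan-3-yl]-4-methyl-3-oxo-6-[(E)-2-methylbut-2-enoyloxy]hexanoate | OC/C(C)=C/[C@H]1OC(=O)[C@@H](COC(C)=O)[C@@H]1[C@@H](OC(=O)/C(C)=C/C)C[C@@](C)(OC(C)=O)C(=O)CC(=O)OC | intermediate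
26 | acylketene from 25 | OC/C(C)=C/[C@H]1OC(=O)[C@@H](COC(C)=O)[C@@H]1[C@@H](OC(=O)/C(C)=C/C)C[C@@](C)(OC(C)=O)C(=O)C=C=O | intermediate
27 | twelve-membered (E)-allyl β-keto lactone (6R,7R,8S,10R,11R) | C/C=C(\C)C(=O)O[C@H]1C[C@@](C)(OC(C)=O)C(=O)CC(=O)OC/C(C)=C/[C@H]2OC(=O)[C@@H](COC(C)=O)[C@@H]21 | intermediate
28 | ten-membered ring β-keto acid (2-carboxy derivative of 29, C2 undefined) | C/C=C(\C)C(=O)O[C@H]1C[C@@](C)(OC(C)=O)C(=O)C(C(=O)O)C/C(C)=C/[C@H]2OC(=O)[C@@H](COC(C)=O)[C@@H]21 | intermediate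
29 | (4E,6R,7R,8S,10R,11R)-10,13-diacetoxy-1-oxo-8-tigloyloxygermacr-4-en-12,6-olide | C/C=C(\C)C(=O)O[C@H]1C[C@@](C)(OC(C)=O)C(=O)CC/C(C)=C/[C@H]2OC(=O)[C@@H](COC(C)=O)[C@@H]21 | intermediate
30 | (4R,5R,6S,7R,8S,10R,11R)-10,13-diacetoxy-4,5-dihydroxy-1-oxo-8-tigloyloxygermacran-12,6-olide | C/C=C(\C)C(=O)O[C@H]1C[C@@](C)(OC(C)=O)C(=O)CC[C@@](C)(O)[C@H](O)[C@H]2OC(=O)[C@@H](COC(C)=O)[C@@H]21 | intermediate
31 | (4R,5S,6S,7R,8S,10R,11R)-10,13-diacetoxy-4,5-epoxy-1-oxo-8-tigloyloxygermacran-12,6-olide | C/C=C(\C)C(=O)O[C@H]1C[C@@](C)(OC(C)=O)C(=O)CC[C@@]2(C)O[C@H]2[C@H]2OC(=O)[C@@H](COC(C)=O)[C@@H]21 | target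

Total step count: 14. Longest linear sequence: 13 (steps 1–3 and 5–14).

**Steps most likely to fail**

Step 12 (new ring contraction). The strained E-ten-membered closure may lose out to re-lactonisation, diene formation or oligomers. The fallback sets out from 25. ClCO2Me and pyridine convert the primary alcohol into the allylic methyl carbonate F1. A conventional high-dilution Tsuji–Trost macrocyclisation (Pd2(dba)3, dppe, THF, slow addition) with the intact β-keto ester as soft nucleophile gives the ten-membered 2-methoxycarbonyl ketone F2. Krapcho demethoxycarbonylation (LiCl, wet DMSO, 120 °C) then comes back to the route at 29.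

Step 11 (thermal macrolactonisation). The methyl β-keto ester may need temperatures at which the β-acetoxy lactone eliminates. The fallback sets out from 21. The same CDI activation is followed by the magnesium salt of 3-(tert-butylsulfanyl)-3-oxopropanoic acid, which gives the S-tert-butyl β-keto thioester F3. AgO2CCF3 with Na2HPO4 in THF at room temperature under high dilution then activates the thioester towards the C3 hydroxyl through the thiophilic metal, with no heating. This comes back to the route at 27.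

Step 9 (allylic oxidation). The alkene is deactivated by the allylic lactone oxygen, and over-oxidation to the enal is likely. The fallback sets out from 20. Schenck ene reaction with singlet oxygen (O2, tetraphenylporphyrin, light, CH2Cl2) gives the transposed C5 allylic hydroperoxide F4, and PPh3 reduces it to the C5 allylic alcohol F5. Catalytic Ph3SiOReO3 (Et2O, 0 °C) effects the 1,3-transposition towards the more substituted alkene and the primary alcohol, coming back to the route at 21.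

**Further compounds**
F1 | step 12 | allylic methyl carbonate of 25 | COC(=O)OC/C(C)=C/[C@H]1OC(=O)[C@@H](COC(C)=O)[C@@H]1[C@@H](OC(=O)/C(C)=C/C)C[C@@](C)(OC(C)=O)C(=O)CC(=O)OC
F2 | step 12 | ten-membered 2-methoxycarbonyl ketone (2-carbomethoxy derivative of 29, C2 undefined) | C/C=C(\C)C(=O)O[C@H]1C[C@@](C)(OC(C)=O)C(=O)C(C(=O)OC)C/C(C)=C/[C@H]2OC(=O)[C@@H](COC(C)=O)[C@@H]21
F3 | step 11 | S-tert-butyl β-keto thioester analogue of 25 | OC/C(C)=C/[C@H]1OC(=O)[C@@H](COC(C)=O)[C@@H]1[C@@H](OC(=O)/C(C)=C/C)C[C@@](C)(OC(C)=O)C(=O)CC(=O)SC(C)(C)C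
F4 | step 9 | C5 allylic hydroperoxide from 20 (isopropenyl at C5, C5 undefined) | C=C(C)C(OO)[C@H]1OC(=O)[C@@H](COC(C)=O)[C@@H]1[C@@H](OC(=O)/C(C)=C/C)C[C@@](C)(OC(C)=O)C(=O)O
F5 | step 9 | C5 allylic alcohol from F4 (C5 undefined) | C=C(C)C(O)[C@H]1OC(=O)[C@@H](COC(C)=O)[C@@H]1[C@@H](OC(=O)/C(C)=C/C)C[C@@](C)(OC(C)=O)C(=O)O
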